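**Assumption:** natural (2R,3R)-(+)-aromadendrin (dihydrokaempferol) is bought as the single enantiomer from a natural-product supplier and its ee is checked by chiral HPLC before use.

## Retrosynthetic overview

- Donor: commodity 4-hydroxybenzaldehyde (1) → Mannich base (2) → quaternary ammonium salt (3), a storable photochemical source of the 4-hydroxybenzyl unit.
- Core: (2R,3R)-(+)-aromadendrin (4) brings rings A, B and C and both stereocentres (C2, C3), so no ring is formed in the route.
- Key disconnections: the two aryl–CH2 bonds at C6 and C8. Under light, 3 gives p-quinone methide (5), which the A ring of 4 captures twice (mono-adducts 6 and 7) to give gericudranin D (8) in one pot.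
- Order of events: donor synthesis (2 steps), then one photochemical double C-benzylation, with no protecting groups.

## Route

**Step 1**
Reactants: 1 4-hydroxybenzaldehyde
Product: 2 4-[(dimethylamino)methyl]phenol
Conditions: Me2NH (2 M in THF, 1.5 equiv), NaBH(OAc)3 (1.5 equiv), AcOH (1 equiv), THF, 0 °C → rt, 12 h; NaHCO3 work-up at pH ≈ 9
Reagents that add atoms: dimethylamine, CNC
Why: Reductive amination with triacetoxyborohydride, which reduces the iminium ion formed from the aldehyde and the secondary amine much faster than the electron-rich aldehyde itself; no stereocentre is involved. (2 is made from commodity 1 because it is only a niche catalogue item.)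

**Step 2**
Reactants: 2 4-[(dimethylamino)methyl]phenol
Product: 3 (4-hydroxybenzyl)trimethylammonium methyl sulfate
Conditions: Me2SO4 (1.0 equiv), acetone, 0 °C → rt, 3 h; filter the precipitated salt
Reagents that add atoms: dimethyl sulfate, COS(=O)(=O)OC
Why: Menshutkin quaternisation, in which the neutral tertiary amine is far more nucleophilic than the un-ionised phenol, so one equivalent methylates only nitrogen and the salt precipitates; the methyl sulfate counter-ion is chosen because, unlike iodide, it is transparent and photo-inert at 254 nm.

**Step 3**
Reactants: 4 (2R,3R)-(+)-aromadendrin; 3 (4-hydroxybenzyl)trimethylammonium methyl sulfate (6 equiv in three portions, 2 equiv incorporated)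
Product: 8 gericudranin D = (2R,3R)-6,8-bis(4-hydroxybenzyl)aromadendrin, via p-quinone methide 5 (not isolated), via 6-(4-hydroxybenzyl)aromadendrin 6 (not isolated), via 8-(4-hydroxybenzyl)aromadendrin 7 (not isolated)
Conditions: 4 (5 mM), hν 254 nm (low-pressure Hg, quartz), MeCN/50 mM aq. phosphate pH 6.5 (1:1), Ar, 15 °C, 3–4 h (HPLC control); RP-HPLC or Sephadex LH-20
Reagents that add atoms: none
Why: Proposed new method: photochemical double Friedel–Crafts-type C-(4-hydroxybenzyl)ation of an unprotected flavanonol A ring. Excitation of the phenol chromophore of 3 triggers excited-state proton transfer to water and loss of NMe3 to give p-quinone methide 5. The partly ionised 7-hydroxy A ring of 4 (a phloroglucinol-type carbon nucleophile) adds to 5 at C6 or C8 and rearomatises to 6/7, and a second capture at the remaining position gives 8. O-adducts (4-hydroxybenzyl ethers) are themselves labile quinone-methide precursors and are recycled, whereas C-adducts are irreversible and the A ring ends fully substituted. The chromophore of 4 is deactivated by fast proton transfer between 5-OH and the C4 carbonyl, so it should act only as a photostable inner filter. No new stereocentre is formed: the (2R,3R) configuration bought in 4 is carried through because pH 6.5 and 15 °C avoid enolisation at C3, and any reversible C2–O1 opening recloses to the trans isomer under control of C3. Closest known reaction types: photogeneration of quinone methides from hydroxybenzyl alcohols and Mannich-base ammonium salts with trapping by N, O and S nucleophiles or vinyl ethers, and thermal acid-catalysed hydroxybenzylation of flavonoid A rings; C–C bond formation between a photogenerated parent p-quinone methide and a polyphenol carbon nucleophile has not been shown.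

## Compound list

1 | 4-hydroxybenzaldehyde | O=Cc1ccc(O)cc1 | starting material
2 | 4-[(dimethylamino)methyl]phenol | CN(C)Cc1ccc(O)cc1 | intermediate
3 | (4-hydroxybenzyl)trimethylammonium methyl sulfate | C[N+](C)(C)Cc1ccc(O)cc1.COS(=O)(=O)[O-] | intermediate
4 | (2R,3R)-(+)-aromadendrin = (2R,3R)-3,5,7-trihydroxy-2-(4-hydroxyphenyl)chroman-4-one | O=C1c2c(O)cc(O)cc2O[C@H](c2ccc(O)cc2)[C@H]1O | starting material
5 | p-quinone methide (4-methylidenecyclohexa-2,5-dien-1-one) | C=C1C=CC(=O)C=C1 | intermediate
6 | (2R,3R)-6-(4-hydroxybenzyl)aromadendrin | O=C1c2c(O)c(Cc3ccc(O)cc3)c(O)cc2O[C@H](c2ccc(O)cc2)[C@H]1O | intermediate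
7 | (2R,3R)-8-(4-hydroxybenzyl)aromadendrin | O=C1c2c(O)cc(O)c(Cc3ccc(O)cc3)c2O[C@H](c2ccc(O)cc2)[C@H]1O | intermediate
8 | gericudranin D = (2R,3R)-3,5,7-trihydroxy-2-(4-hydroxyphenyl)-6,8-bis(4-hydroxybenzyl)chroman-4-one | O=C1c2c(O)c(Cc3ccc(O)cc3)c(O)c(Cc3ccc(O)cc3)c2O[C@H](c2ccc(O)cc2)[C@H]1O | target

## Step count and risks

Total steps: 3. Longest linear sequence: 3 (1 → 2 → 3 → 8); 4 enters in the last step.

**Step 3 (the proposed new step, highest risk).** Compound 4 absorbs part of the 254 nm light, 5 can oligomerise or be hydrated, the second benzylation may lag, and the pendant phenol rings could be alkylated. The fallback uses known chemistry and no light. It sets out from 4, which is heated with commercial 4-hydroxybenzyl alcohol (OCc1ccc(O)cc1, 3 equiv) and catalytic p-TsOH in dioxane at 60–70 °C under argon. This is the established thermal Brønsted-acid Friedel–Crafts hydroxybenzylation of flavonoid A rings. It runs through the same mono-adducts 6 and 7 and comes back to the route at 8. Any cis-epimer formed under acid re-equilibrates to the trans isomer, because C3 is untouched.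

**Step 2.** Risks are partial O-methylation, a hygroscopic salt, or traces of methylating agent carried into the photolysis. The fallback avoids alkylation altogether. It sets out from 2, which is treated with HCl in ether to give its hydrochloride, 4-[(dimethylammonio)methyl]phenol chloride F2. F2 is used directly as the donor under the step 3 irradiation conditions with 4; protonated Mannich bases are known photochemical quinone-methide precursors that expel the secondary amine. It comes back to the route at 8.

**Step 1.** Risks are sluggish iminium formation from the electron-rich aldehyde, over-reduction to the benzyl alcohol, and losses on isolating the amphoteric product. The fallback changes the bond-forming logic from reductive amination to substitution. It sets out from 1, which is reduced with NaBH4 in MeOH to 4-hydroxybenzyl alcohol F1. F1 is then heated with 40% aqueous dimethylamine in a sealed tube at about 110 °C, where thermal quinone-methide formation and amine addition occur. It comes back to the route at 2.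

## Further compounds

F1 | step 1 | 4-hydroxybenzyl alcohol | OCc1ccc(O)cc1
F2 | step 2 | 4-[(dimethylammonio)methyl]phenol chloride (hydrochloride of 2) | C[NH+](C)Cc1ccc(O)cc1.[Cl-]
F0 | step 3 | none | none
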